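The target is (S)-abscisic acid whose C8' methyl, the C6' methyl cis to the side chain, bears an oxygen acylated by methyl (R)-3-hydroxy-3-methylglutarate. Everything rests on disconnecting the C8'–O bond back to a plain methyl group. In one operation a carboxyl at C5, left on C1' after the side chain of abscisic acid is cut away, oxidises that methyl to a cis-fused γ-lactone on the six-membered ring A; the step exploits the γ-relationship between the C5 carboxyl on C1' and the geminal methyls on the hydrogen-free quaternary C6', and it creates the C6' stereocentre. The precursor is the C1'-acetoxy ring carboxylic acid with the C4' enone free.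

Key step: step 4

Remark on numbering: abscisic acid numbering is used (side chain C1–C5, ring A carbons C1'–C6', C7' the methyl on C2', C8' the C6' methyl cis to the side chain, C9' the one trans); ring B is the five-membered lactone.

Remark on the glutarate unit (assumption): with (R)-mevalonolactone the target configuration arises only if mevalonate C1 becomes the ester to O8' and mevalonate C5 is oxidised to the methyl ester; the opposite assignment would give the epimer.

Remark on C4': the ketone is masked as a dioxolane after the key step, because a free 8'-hydroxyl adds to the enone at C2' (phaseic-acid-type cyclisation) and because an unmasked ketone would be reduced in step 6 to a secondary alcohol that competes in the acylation of step 13.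

Step 1
Reactants: 1 (S)-abscisic acid
Product: 3 (S)-1'-O-acetylabscisic acid, via mixed anhydride 2 (not isolated)
Conditions: Ac2O (4 equiv), Sc(OTf)3 (2 mol%), MeCN, −20 → 0 °C; then aq. NaHCO3/THF, rt; acidify to pH 3
Reagents that add atoms: acetic anhydride, CC(=O)OC(C)=O
Why: Lewis-acid-catalysed esterification with Ac2O activated by Sc(OTf)3 should reach the shielded tertiary C1' hydroxyl at low temperature, ionisation at C1' being disfavoured because both allylic arms are electron-poor, while the carboxyl, acetylated only as mixed anhydride 2, is freed again by the bicarbonate hydrolysis, so C1' keeps the configuration of 1.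

Step 2
Reactants: 3 (S)-1'-O-acetylabscisic acid
Product: 5 (1S)-1-formyl-2,6,6-trimethyl-4-oxocyclohex-2-en-1-yl acetate, via secondary ozonide 4 (not isolated)
Conditions: O3 (1.05 equiv, Sudan Red 7B end point), CH2Cl2, −78 °C; Me2S, −78 °C → rt; aq. NaHCO3 wash
Reagents that add atoms: ozone, [O-][O+]=O
Why: Ozonolysis by the Criegee mechanism should occur at C4=C5, the distal and most electron-rich alkene of the dienoic acid, before the enoate C2=C3 or the ring enone C2'=C3' is touched, and reduction of the ozonide with Me2S gives the C5 aldehyde with C1' unchanged while the acidic C1–C4 fragment goes into the bicarbonate wash.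

Step 3
Reactants: 5 (1S)-1-formyl-2,6,6-trimethyl-4-oxocyclohex-2-en-1-yl acetate
Product: 6 (1S)-1-acetoxy-2,6,6-trimethyl-4-oxocyclohex-2-ene-1-carboxylic acid
Conditions: NaClO2, NaH2PO4, 2-methylbut-2-ene, t-BuOH/H2O, 0 °C → rt
Reagents that add atoms: sodium chlorite, [Na+].[O-]Cl=O
Why: Pinnick oxidation, in which chlorous acid adds to the aldehyde and fragments to the acid under buffered conditions that spare the tertiary acetate and the enone, 2-methylbut-2-ene consuming the hypochlorous acid, and the α-carbon has no hydrogen, so C1' cannot epimerise.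

Step 4
Reactants: 6 (1S)-1-acetoxy-2,6,6-trimethyl-4-oxocyclohex-2-ene-1-carboxylic acid
Product: 7 (3aS,7aR)-7a-acetoxy-3a,7-dimethyl-3a,4-dihydro-2-benzofuran-1,5(3H,7aH)-dione
Conditions: Pd(OAc)2 (10 mol%), N-acetyl-β-alanine (20 mol%), t-BuOOH (70% aq., 2.5 equiv), CsHCO3 (0.5 equiv), (CF3)2CHOH, 60 °C
Reagents that add atoms: none
Why: The carboxylate of 6 binds divalent palladium and the N-acyl amino acid ligand serves as internal base for concerted metalation–deprotonation of a C8'–H bond, which gives a six-membered palladacycle (Pd, O, C5, C1', C6', C8'); the peroxide oxidises this to tetravalent palladium, and C–O reductive elimination, an SN2-type attack of the carboxylate oxygen on C8', releases lactone 7 and divalent palladium. The closest known reaction type is the Pd(OAc)2-catalysed γ-methyl C–H lactonisation of free aliphatic acids that have a β-quaternary carbon. Ring B, the five-membered lactone, closes in a 5-exo-tet sense by contraction of the palladacycle. The new C6' stereocentre is controlled by the C1' centre taken from 1, since the carboxyl can reach only the geminal methyl on its own face and the ring fusion is therefore cis. The step must select C8' over C9', the allylic C7' methyl and the C5' methylene: the carboxyl prefers the pseudo-axial site on C1' (an equatorial C1' substituent suffers allylic strain with the C2' methyl), where it is gauche to C8' and anti to C9', the planar C7' methyl cannot join a puckered palladacycle from that site, methyl C–H bonds are metalated before methylene ones, and C6' has no hydrogen, so β-hydride loss cannot intervene. The acetate stops the C1' oxygen from chelating palladium and from triggering oxidative decarboxylation, as a free α-hydroxy acid would.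

Step 5
Reactants: 7 (3aS,7aR)-7a-acetoxy-3a,7-dimethyl-3a,4-dihydro-2-benzofuran-1,5(3H,7aH)-dione
Product: 8 C4' ethylene ketal of lactone 7 (spiro-1,3-dioxolane at the former ketone carbon)
Conditions: (TMSOCH2)2 (3 equiv), TMSOTf (5 mol%), CH2Cl2, −78 → −20 °C; pyridine quench
Reagents that add atoms: 1,2-bis(trimethylsilyloxy)ethane, C[Si](C)(C)OCCO[Si](C)(C)C
Why: Trimethylsilyl-triflate-catalysed ketalisation with the bis-silyl ether of ethylene glycol converts the C4' ketone into its dioxolane at low temperature without moving the C2'=C3' bond, which makes the coming hydride step chemoselective and removes the Michael acceptor that a free 8'-hydroxyl would attack at C2'.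

Step 6
Reactants: 8 C4' ethylene ketal of lactone 7
Product: 9 lactol with free C1' hydroxyl (C5 hemiacetal bridged to O8', both anomers, dioxolane at C4')
Conditions: i-Bu2AlH (4.5 equiv), CH2Cl2, −78 °C; MeOH, then aq. KNaC4H4O6, rt
Reagents that add atoms: none
Why: Partial reduction of a lactone with i-Bu2AlH at −78 °C stops at the aluminium hemiacetal and so delivers the lactol, the same reagent cleaving the tertiary acetate reductively while the dioxolane is inert; the new lactol carbon forms as both anomers, which is harmless because it becomes sp2 in step 7.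

Step 7
Reactants: 9 lactol with free C1' hydroxyl
Product: 10 (E)-alkenyl pinacolboronate diol (C5=C4–Bpin on C1', free 1'- and 8'-hydroxyls, dioxolane at C4')
Conditions: CrCl2 (10 equiv), LiI (5 equiv), Cl2CHBpin (2.5 equiv), THF, 0 °C → rt
Reagents that add atoms: 2-(dichloromethyl)-4,4,5,5-tetramethyl-1,3,2-dioxaborolane, ClC(Cl)B1OC(C)(C)C(C)(C)O1
Why: Takai–Utimoto borylolefination, in which the geminal dichromium species formed from the dihalomethylboronate adds to the hydroxy aldehyde in equilibrium with the lactol and the bulky adduct eliminates to the E-alkenylboronate, the reagent being unreactive towards free hydroxyls, the dioxolane and the ring alkene.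

Step 8
Reactants: 11 (R)-mevalonolactone
Product: 13 benzyl (3R)-3,5-dihydroxy-3-methylpentanoate, via potassium (R)-mevalonate 12 (not isolated)
Conditions: KOH (1.0 equiv), H2O/MeOH, rt; evaporate; BnBr, Bu4NI (cat.), DMF, rt
Reagents that add atoms: potassium hydroxide, [K+].[OH-]; benzyl bromide, BrCc1ccccc1
Why: Saponification opens the δ-lactone and SN2 O-alkylation of the carboxylate with benzyl bromide locks the open form as the C1 benzyl ester, which marks mevalonate C1 as the carboxyl that will later acylate O8'; the tertiary carbinol centre is not touched.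

Step 9
Reactants: 13 benzyl (3R)-3,5-dihydroxy-3-methylpentanoate
Product: 14 (3R)-5-(benzyloxy)-3-hydroxy-3-methyl-5-oxopentanoic acid
Conditions: TEMPO (20 mol%), PhI(OAc)2 (2.2 equiv), MeCN/H2O 1:1, rt
Reagents that add atoms: water, O
Why: Oxoammonium (TEMPO) oxidation with PhI(OAc)2 in aqueous acetonitrile takes the primary alcohol through the aldehyde hydrate to the carboxylic acid and cannot oxidise the tertiary alcohol.

Step 10
Reactants: 14 (3R)-5-(benzyloxy)-3-hydroxy-3-methyl-5-oxopentanoic acid
Product: 15 1-benzyl 5-methyl (3R)-3-hydroxy-3-methylpentanedioate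
Conditions: MeI (1.5 equiv), KHCO3 (1.2 equiv), DMF, rt
Reagents that add atoms: iodomethane, CI
Why: SN2 alkylation of the carboxylate with iodomethane under bicarbonate is too mildly basic to cause retro-aldol cleavage or elimination of the β-hydroxy diester, and it makes the former mevalonate C5 the methyl ester end.

Step 11
Reactants: 15 1-benzyl 5-methyl (3R)-3-hydroxy-3-methylpentanedioate
Product: 16 1-benzyl 5-methyl (3R)-3-methyl-3-(triethylsilyloxy)pentanedioate
Conditions: TESOTf (1.5 equiv), 2,6-lutidine (2 equiv), CH2Cl2, −78 → 0 °C
Reagents that add atoms: triethylsilyl trifluoromethanesulfonate, CC[Si](CC)(CC)OS(=O)(=O)C(F)(F)F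
Why: Silylation with a silyl triflate and a hindered pyridine base is the standard way to cap a tertiary alcohol, and the triethylsilyl ether prevents self-acylation or β-lactone formation when the acid is activated in step 13.

Step 12
Reactants: 16 1-benzyl 5-methyl (3R)-3-methyl-3-(triethylsilyloxy)pentanedioate
Product: 17 (3S)-5-methoxy-3-methyl-5-oxo-3-(triethylsilyloxy)pentanoic acid (same spatial arrangement as 16; the descriptor changes by ranking only)
Conditions: H2 (1 atm), 10% Pd/C, EtOAc, rt
Reagents that add atoms: none
Why: Hydrogenolysis of the benzylic C–O bond over Pd/C in ethyl acetate frees the C1 carboxyl while the methyl ester and the tertiary silyl ether persist in the non-protic solvent.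

Step 13
Reactants: 10 (E)-alkenyl pinacolboronate diol; 17 (3S)-5-methoxy-3-methyl-5-oxo-3-(triethylsilyloxy)pentanoic acid
Product: 18 8'-O-glutarate ester of 10 (silyl-protected methyl glutarate on O8', C1' hydroxyl free, boronate and dioxolane intact)
Conditions: EDC·HCl (1.5 equiv), DMAP (0.5 equiv), CH2Cl2, 0 °C → rt
Reagents that add atoms: none
Why: Steglich esterification, in which the acylpyridinium ion formed from the carbodiimide-activated acid and DMAP acylates the primary C8' hydroxyl, the only hydroxyl that can react since the C1' carbinol is tertiary and shielded, while boronate and dioxolane are spectators.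

Step 14
Reactants: 19 but-2-ynoic acid
Product: 20 (Z)-3-iodobut-2-enoic acid
Conditions: NaI (1.6 equiv), AcOH, 115 °C
Reagents that add atoms: sodium iodide, [Na+].[I-]
Why: Hydroiodination of the ynoic acid by conjugate addition of iodide and anti protonation gives the Z β-iodo acid, with iodine and carboxyl cis, as is established for this alkynoic acid in hot acetic acid.

Step 15
Reactants: 18 8'-O-glutarate ester of 10; 20 (Z)-3-iodobut-2-enoic acid
Product: 21 protected target (2Z,4E-dienoic acid with C4' dioxolane and triethylsilyl ether on the glutarate)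
Conditions: Pd(dppf)Cl2 (5 mol%), K3PO4 (3.5 equiv), THF/H2O 9:1, rt, dark; acidify to pH 3
Reagents that add atoms: none
Why: Suzuki–Miyaura coupling proceeds with retention of configuration at both alkenyl carbons, so the E-boronate and the Z-iodide give the 2Z,4E-dienoic acid, the iodo acid reacting as its carboxylate and the mild phosphate base at room temperature sparing the esters, the silyl ether and the dioxolane.

Step 16
Reactants: 21 protected target
Product: 22 target, (2Z,4E)-5-[(1R,6S)-1-hydroxy-6-({[(3R)-3-hydroxy-5-methoxy-3-methyl-5-oxopentanoyl]oxy}methyl)-2,6-dimethyl-4-oxocyclohex-2-en-1-yl]-3-methylpenta-2,4-dienoic acid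
Conditions: 1 M aq. HCl/THF 1:4, 0 °C → rt, dark
Reagents that add atoms: water, O
Why: Acid-catalysed hydrolysis of the dioxolane through the allylic oxocarbenium ion and protodesilylation of the tertiary silyl ether take place in dilute aqueous acid, conditions under which the tertiary allylic alcohol, the Z,E-dienoic acid and both carboxylic esters should be stable, so no stereocentre or alkene geometry changes.

Compound list
1 | (S)-abscisic acid, (2Z,4E)-5-[(1S)-1-hydroxy-2,6,6-trimethyl-4-oxocyclohex-2-en-1-yl]-3-methylpenta-2,4-dienoic acid | CC1=CC(=O)CC(C)(C)[C@@]1(O)/C=C/C(C)=C\C(=O)O | starting material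
2 | acetic mixed anhydride of 3 at the C1 carboxyl | CC1=CC(=O)CC(C)(C)[C@@]1(OC(C)=O)/C=C/C(C)=C\C(=O)OC(C)=O | intermediate
3 | (S)-1'-O-acetylabscisic acid, (2Z,4E)-5-[(1S)-1-acetoxy-2,6,6-trimethyl-4-oxocyclohex-2-en-1-yl]-3-methylpenta-2,4-dienoic acid | CC1=CC(=O)CC(C)(C)[C@@]1(OC(C)=O)/C=C/C(C)=C\C(=O)O | intermediate
4 | secondary ozonide of 3 across C4=C5 (1,2,4-trioxolane, mixture at the two ring acetal carbons) | CC1=CC(=O)CC(C)(C)[C@@]1(OC(C)=O)C2OC(OO2)/C(C)=C\C(=O)O | intermediate
5 | (1S)-1-formyl-2,6,6-trimethyl-4-oxocyclohex-2-en-1-yl acetate | CC1=CC(=O)CC(C)(C)[C@@]1(OC(C)=O)C=O | intermediate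
6 | (1S)-1-acetoxy-2,6,6-trimethyl-4-oxocyclohex-2-ene-1-carboxylic acid | CC1=CC(=O)CC(C)(C)[C@@]1(OC(C)=O)C(=O)O | intermediate
7 | (3aS,7aR)-7a-acetoxy-3a,7-dimethyl-3a,4-dihydro-2-benzofuran-1,5(3H,7aH)-dione, cis-fused | O=C1OC[C@]2(C)CC(=O)C=C(C)[C@]12OC(C)=O | intermediate
8 | C4' ethylene ketal of 7 (spiro-1,3-dioxolane at C5 of the benzofuranone, 3aS,7aR) | O=C1OC[C@]2(C)CC3(OCCO3)C=C(C)[C@]12OC(C)=O | intermediate
9 | lactol from 8: C1 hemiacetal (both anomers), free 7a-hydroxyl, dioxolane retained, 3aS,7aR | OC1OC[C@]2(C)CC3(OCCO3)C=C(C)[C@]12O | intermediate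
10 | (E)-alkenyl pinacolboronate diol: ring A with C4' dioxolane, C1' carrying OH and (E)-CH=CH–Bpin, C6' carrying CH3 and CH2OH cis to the alkenyl group | OC[C@]1(C)CC2(OCCO2)C=C(C)[C@]1(O)/C=C/B1OC(C)(C)C(C)(C)O1 | intermediate
11 | (R)-mevalonolactone | C[C@@]1(O)CCOC(=O)C1 | starting material
12 | potassium (R)-mevalonate, potassium (3R)-3,5-dihydroxy-3-methylpentanoate | OCC[C@@](C)(O)CC(=O)[O-].[K+] | intermediate
13 | benzyl (3R)-3,5-dihydroxy-3-methylpentanoate | OCC[C@@](C)(O)CC(=O)OCc1ccccc1 | intermediate
14 | (3R)-5-(benzyloxy)-3-hydroxy-3-methyl-5-oxopentanoic acid | OC(=O)C[C@@](C)(O)CC(=O)OCc1ccccc1 | intermediate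
15 | 1-benzyl 5-methyl (3R)-3-hydroxy-3-methylpentanedioate | COC(=O)C[C@@](C)(O)CC(=O)OCc1ccccc1 | intermediate
16 | 1-benzyl 5-methyl (3R)-3-methyl-3-(triethylsilyloxy)pentanedioate | COC(=O)C[C@@](C)(O[Si](CC)(CC)CC)CC(=O)OCc1ccccc1 | intermediate
17 | (3S)-5-methoxy-3-methyl-5-oxo-3-(triethylsilyloxy)pentanoic acid | COC(=O)C[C@@](C)(O[Si](CC)(CC)CC)CC(=O)O | intermediate
18 | 8'-O-[(3R)-5-methoxy-3-methyl-5-oxo-3-(triethylsilyloxy)pentanoyl] ester of 10 | COC(=O)C[C@@](C)(O[Si](CC)(CC)CC)CC(=O)OC[C@]1(C)CC2(OCCO2)C=C(C)[C@]1(O)/C=C/B1OC(C)(C)C(C)(C)O1 | intermediate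
19 | but-2-ynoic acid | CC#CC(=O)O | starting material
20 | (Z)-3-iodobut-2-enoic acid | C/C(I)=C/C(=O)O | intermediate
21 | protected target: 22 with C4' as dioxolane and the glutarate hydroxyl as triethylsilyl ether | COC(=O)C[C@@](C)(O[Si](CC)(CC)CC)CC(=O)OC[C@]1(C)CC2(OCCO2)C=C(C)[C@]1(O)/C=C/C(C)=C\C(=O)O | intermediate
22 | (2Z,4E)-5-[(1R,6S)-1-hydroxy-6-({[(3R)-3-hydroxy-5-methoxy-3-methyl-5-oxopentanoyl]oxy}methyl)-2,6-dimethyl-4-oxocyclohex-2-en-1-yl]-3-methylpenta-2,4-dienoic acid | COC(=O)C[C@@](C)(O)CC(=O)OC[C@]1(C)CC(=O)C=C(C)[C@]1(O)/C=C/C(C)=C\C(=O)O | target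

Total step count: 16. Longest linear sequence: 10 steps (steps 1–7, 13, 15 and 16).

Steps most likely to fail

Step 4. The α-acyloxy carboxylate may bind palladium too weakly for cyclometalation to start. Metalation may also stray to C9' or C7', the acetate may shift to the carboxylate and open the way to oxidative decarboxylation, or the peroxide may attack the enone. The fallback replaces organopalladium C–H cleavage by a radical relay; it sets out from 6 and comes back at 7. Acid 6 would be converted with (COCl)2 and catalytic DMF into acid chloride F1 and then with NH3 in THF at −40 °C into primary amide F2. Irradiation of F2 with Pb(OAc)4 and I2 in CH2Cl2 under visible light should give N-iodoamide F3, whose amidyl radical abstracts hydrogen from the facing C8' methyl through a six-membered transition state (Hofmann–Löffler–Freytag-type 1,5-hydrogen transfer). Iodine transfer would give C8' iodide F4, the amide oxygen would displace iodide to give iminolactone F5, and aqueous acid would hydrolyse F5 to lactone 7. The electrophilic amidyl radical should spare the electron-poor C5' and C7' hydrogens.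

Step 7. The lactol may stay closed, so that the chromium reagent meets no carbonyl, or addition to the neopentyl-type α-hydroxy aldehyde may be slower than decay of the reagent. The fallback uses alkyne homologation and hydroboration instead of direct olefination; it sets out from 9 and comes back at 10. Ohira–Bestmann homologation of lactol 9 (dimethyl (1-diazo-2-oxopropyl)phosphonate, K2CO3, MeOH, rt), which engages lactols through their open form under base, would give terminal alkyne F6. Copper-catalysed hydroboration of F6 (CuCl, NaOt-Bu, Xantphos, B2pin2, MeOH, THF, rt) should then give, by syn borylcupration and protonation, the E-alkenylboronate 10.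

Step 1. Acylation of the shielded tertiary hydroxyl may stay incomplete, or the Lewis acid may ionise C1' and cause allylic transposition or elimination. The fallback delivers the acetyl group intramolecularly after the side chain has been cut; it sets out from 1 and comes back at 6. Ozonolysis of unprotected 1 under the conditions of step 2 would give, through secondary ozonide F7, hydroxy aldehyde F8, and Pinnick oxidation would give hydroxy acid F9. Neat acetyl chloride at 40 °C should convert the carboxyl of F9 into mixed anhydride F10, from which the acetyl group passes to the neighbouring C1' oxygen through a five-membered transition state; aqueous work-up would give acid 6.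

Further compounds
F1 | step 4 | (1S)-1-(chlorocarbonyl)-2,6,6-trimethyl-4-oxocyclohex-2-en-1-yl acetate | CC1=CC(=O)CC(C)(C)[C@@]1(OC(C)=O)C(Cl)=O
F2 | step 4 | (1S)-1-carbamoyl-2,6,6-trimethyl-4-oxocyclohex-2-en-1-yl acetate | CC1=CC(=O)CC(C)(C)[C@@]1(OC(C)=O)C(N)=O
F3 | step 4 | N-iodo derivative of amide F2 | CC1=CC(=O)CC(C)(C)[C@@]1(OC(C)=O)C(=O)NI
F4 | step 4 | C8' iodide of amide F2 (iodomethyl on C6' cis to the carbamoyl group) | IC[C@]1(C)CC(=O)C=C(C)[C@]1(OC(C)=O)C(N)=O
F5 | step 4 | iminolactone, the 1-imino analogue of lactone 7 | N=C1OC[C@]2(C)CC(=O)C=C(C)[C@]12OC(C)=O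
F6 | step 7 | terminal alkyne: ring A with C4' dioxolane, C1' carrying OH and ethynyl, C6' carrying CH3 and CH2OH cis to the ethynyl group | OC[C@]1(C)CC2(OCCO2)C=C(C)[C@]1(O)C#C
F7 | step 1 | secondary ozonide of 1 across C4=C5 | CC1=CC(=O)CC(C)(C)[C@@]1(O)C2OC(OO2)/C(C)=C\C(=O)O
F8 | step 1 | (1S)-1-hydroxy-2,6,6-trimethyl-4-oxocyclohex-2-ene-1-carbaldehyde | CC1=CC(=O)CC(C)(C)[C@@]1(O)C=O
F9 | step 1 | (1S)-1-hydroxy-2,6,6-trimethyl-4-oxocyclohex-2-ene-1-carboxylic acid | CC1=CC(=O)CC(C)(C)[C@@]1(O)C(=O)O
F10 | step 1 | acetic (1S)-1-hydroxy-2,6,6-trimethyl-4-oxocyclohex-2-ene-1-carboxylic anhydride | CC1=CC(=O)CC(C)(C)[C@@]1(O)C(=O)OC(C)=O
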